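Count what is left.

the same everywhere: free catalyst 0.40 mM; added ligand 0.21 mM

| run | substrate | partner | remark | time |
|---|---|---|---|---|
| Tuesday's | 0.016 M | 0.0192 M | run made earlier |  |
| Saturday's | 0.011 M | 0.0192 M | run made earlier |  |
| Thursday's | 0.024 M | 0.0192 M | run made earlier |  |
| autumn | 0.016 M | 0.0192 M | everything together at the start | 3.0 d |
| dawn | 0.016 M (fed, over 2.5 d) | 0.0192 M | all else is in the flask from the start; the feed brings no volume worth counting | 3.0 d |
| summer | 0.016 M | 0.0192 M (fed, over 2.5 d) | all else is in the flask from the start; the feed brings no volume worth counting | 3.0 d |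

| Tuesday's: time / d | Tuesday's: target / % | Saturday's: time / d | Saturday's: target / % | Thursday's: time / d | Thursday's: target / % |
|---|---|---|---|---|---|
| 0.500 | 16 | 0.250 | 10 | 0.500 | 11 |
| 1.04 | 29 | 0.417 | 16 | 1.04 | 23 |
| 1.67 | 42 | 0.625 | 21 | 1.67 | 38 |
| 2.08 | 44 | 1.04 | 36 | 2.08 | 39 |
| 2.50 | 51 | 1.67 | 45 | 2.50 | 41 |
| 3.00 | 56 | 3.00 | 63 | 3.00 | 44 |

(each reading ± 2 percentage points)

- the best flask by amount of target, in percent of the substrate charged; "all alike" if 1.5 percentage points covers them all (autumn / dawn / summer / all alike)
- amount of target at the end, in percent of the substrate charged, autumn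
- amount of target at the end, in percent of the substrate charged, dawn
- amount of target at the end, in percent of the substrate charged, summer

- the earlier runs were read with a standard deviation of 2 percentage points

1. Compare Tuesday's run with Saturday's. The [partner], free catalyst and added ligand match, and the [substrate] at the start differs. At 3.00 d, Tuesday's run reads 8.96 mM of target and Saturday's 6.93 mM. Tuesday's run still reads lower in percent, because its amount is up on Saturday's by a smaller factor than its charge.

2. So work with the share not yet target. Tuesday's run gives 0.274 d⁻¹ for the leaving rate κ, the natural log of one over that share, divided by the time. Saturday's run gives 0.331 d⁻¹, so these two readings put κ higher at the smaller charge.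

3. Autumn has Tuesday's charges, so I expect about 56%, give or take 2 points.

4. In a steady feed, the average parcel has 1.75 d in the flask. I treat dawn and summer alike, though no run varied partner, and this is the weak step. Tuesday's κ then gives 38.1% and Saturday's gives 44.0%. I commit to that band for both, with autumn ahead.

5. The forecast gives 56% for autumn, 35% for dawn and 50% for summer, with autumn best, and says: “Summer is poorly determined, because partner was never varied”.

6. The flasks give 54.7% for autumn, 42.1% for dawn and 42.7% for summer, with autumn best. Dawn and summer fall inside my band.

    substrate + free catalyst → free catalyst + open intermediate (k = 1100 M⁻¹ h⁻¹)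
    target ⇌ isomer of the product (K = 0.340, k = 0.0520 h⁻¹)
    free catalyst + added ligand ⇌ idle complex, settled at all times (K = 5800 M⁻¹)
    partner + catalyst intermediate → free catalyst + target (k = 110 M⁻¹ h⁻¹)
    free catalyst → spent catalyst (k = 4.00 × 10⁻⁴ h⁻¹)
    free catalyst + open intermediate ⇌ catalyst intermediate (K = 100 M⁻¹, k = 1200 M⁻¹ h⁻¹)

7. Autumn is not at rest at 3.00 d: 27.0% of the substrate charged still stands as open intermediate, and partner is at 39.6% of its charge. Run κ out to ten times the time and you leave 0.0272% of autumn's charge outside the target. At 30.0 d, autumn instead has 74.6% as target and 25.4% as isomer of the product, with open intermediate down to 0.0759%. For dawn, κ leaves 0.0383%, yet at 30.0 d dawn holds 74.6% as target and 25.3% as isomer of the product.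

The data come from a simulation with made-up constants, and the scatter is random.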